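**Plan**
The target is cut first at the three CH=C(CH3)2 double bonds of the prenyl groups on C6 and C8 of the phloroglucinol A ring and on C5′ of the guaiacyl B ring. Each prenyl is an aryl–CH2–CH=CH2 allyl group whose terminal CH2 is replaced by C(CH3)2, so the target maps onto a triallylflavanone plus 2-methyl-2-butene.
The triallylflavanone is then cut at C2–C1′ (chromone + arylboronic acid), at O1–C2/C2–C3 of the pyranone (acetophenone + one carbon) and at the three aryl–allyl bonds (allyl ethers, Claisen).
Forward: both benzene rings are bought; the A-ring ketone is diallylated, the pyranone is closed as a chromone (the only ring made), the allylated B ring is attached at C2, the MOM groups are removed with acid while the side chains are still allyl, and the three allyls are converted to prenyls last.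
The single stereocentre, C2 (S), is set by catalyst control in the Rh/chiral-diene conjugate arylation and afterwards sees only acidic and neutral conditions.

Key step: step 11

Assumption: the chiral diene is taken to select the same face of the chromone C2=C3 bond as it does on 2-cyclohexenone, which points to the (S,S)-ligand for (2S); the mirror-image ligand would be used if the first run showed the opposite sense.

**Step 1**
Reactants: 1 2,4,6-trihydroxyacetophenone; 2 allyl bromide
Product: 3 1-[2,4-bis(allyloxy)-6-hydroxyphenyl]ethanone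
Conditions: 2 (2.1 equiv), K2CO3 (2.2 equiv), acetone, reflux
Reagents that add atoms: allyl bromide (2), C=CCBr
Why: Williamson O-allylation with a weak base in an aprotic solvent should take the 4-OH and one ortho OH, the last phenol being held back by its hydrogen bond to the acetyl carbonyl.

**Step 2**
Reactants: 3 1-[2,4-bis(allyloxy)-6-hydroxyphenyl]ethanone
Product: 4 1-(3,5-diallyl-2,4,6-trihydroxyphenyl)ethanone
Conditions: PhNEt2, 200 °C, sealed tube, Ar
Reagents that add atoms: none
Why: Double aromatic Claisen rearrangement; because C1 carries the acetyl group, each allyl can only end on C3 or C5, by a direct ortho [3,3] shift or by an ortho shift followed by a Cope shift to the para carbon, so all pathways converge on the 3,5-diallyl triol.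

**Step 3**
Reactants: 4 1-(3,5-diallyl-2,4,6-trihydroxyphenyl)ethanone
Product: 5 1-[3,5-diallyl-2-hydroxy-4,6-bis(methoxymethoxy)phenyl]ethanone
Conditions: MOMCl (2.2 equiv), i-Pr2NEt, CH2Cl2, 0 °C to rt
Reagents that add atoms: chloromethyl methyl ether (MOMCl), COCCl
Why: MOM etherification of the 4-OH and one ortho OH under amine base; the remaining carbonyl-chelated phenol is unreactive and is kept as the future ring oxygen.

**Step 4**
Reactants: 5 1-[3,5-diallyl-2-hydroxy-4,6-bis(methoxymethoxy)phenyl]ethanone
Product: 7 6,8-diallyl-5,7-bis(methoxymethoxy)-4H-chromen-4-one, via dimethylamino enone 6 (not isolated)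
Conditions: Me2NCH(OMe)2, toluene, 95 °C; evaporate; AcOH (3 equiv), CH2Cl2, 40 °C
Reagents that add atoms: N,N-dimethylformamide dimethyl acetal, COC(OC)N(C)C
Why: Enaminone chromone synthesis: the methyl ketone condenses with the amide acetal, then under acetic acid the chelated phenol adds to the β-carbon and dimethylamine is expelled to close the pyranone, the acid being too weak to cleave aryl MOM ethers.

**Step 5**
Reactants: 8 4-bromo-2-methoxyphenol; 2 allyl bromide
Product: 9 1-(allyloxy)-4-bromo-2-methoxybenzene
Conditions: 2 (1.2 equiv), K2CO3, acetone, reflux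
Reagents that add atoms: allyl bromide (2), C=CCBr
Why: Williamson O-allylation of a simple phenol.

**Step 6**
Reactants: 9 1-(allyloxy)-4-bromo-2-methoxybenzene
Product: 10 2-allyl-4-bromo-6-methoxyphenol
Conditions: PhNEt2, 200 °C, Ar
Reagents that add atoms: none
Why: Aromatic ortho-Claisen rearrangement to the only free ortho carbon, the other ortho position carrying the methoxy group and the para position the bromine.

**Step 7**
Reactants: 10 2-allyl-4-bromo-6-methoxyphenol
Product: 11 1-allyl-5-bromo-3-methoxy-2-(methoxymethoxy)benzene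
Conditions: MOMCl, i-Pr2NEt, CH2Cl2, 0 °C to rt
Reagents that add atoms: chloromethyl methyl ether (MOMCl), COCCl
Why: MOM etherification masks the phenol so that it neither quenches the organolithium of step 8 nor forms a phenoxide in step 9.

**Step 8**
Reactants: 11 1-allyl-5-bromo-3-methoxy-2-(methoxymethoxy)benzene
Product: 14 [3-allyl-5-methoxy-4-(methoxymethoxy)phenyl]boronic acid, via aryllithium 12 (not isolated), via lithium triisopropoxyborate 13 (not isolated)
Conditions: n-BuLi, THF, −78 °C; B(Oi-Pr)3, −78 °C to rt; 1 M HCl to pH 5, 0 °C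
Reagents that add atoms: triisopropyl borate, CC(C)OB(OC(C)C)OC(C)C; water, O
Why: Bromine–lithium exchange at −78 °C is much faster than deprotonation of the allylic CH2, and trapping with the borate followed by mild hydrolysis should give the boronic acid with the MOM ether intact.

**Step 9**
Reactants: 7 6,8-diallyl-5,7-bis(methoxymethoxy)-4H-chromen-4-one; 14 [3-allyl-5-methoxy-4-(methoxymethoxy)phenyl]boronic acid
Product: 15 (2S)-6,8-diallyl-2-[3-allyl-5-methoxy-4-(methoxymethoxy)phenyl]-5,7-bis(methoxymethoxy)chroman-4-one
Conditions: 14 (2.5 equiv), [RhCl(C2H4)2]2 (3 mol%), (S,S)-Ph-bod* (6.6 mol%), KOH (0.2 equiv), toluene/H2O 10:1, 40 °C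
Reagents that add atoms: none
Why: Hayashi–Miyaura asymmetric 1,4-addition: the aryl–Rh(I) species held by the C2-symmetric diene carbometalates the chromone C2=C3 bond on one enantiotopic face, setting C2 as (S) under catalyst control, and water protonates the oxa-π-allyl rhodium; the MOM ethers prevent phenoxide formation and the unactivated allyl groups should not compete with the enone for insertion.

**Step 10**
Reactants: 15 (2S)-6,8-diallyl-2-[3-allyl-5-methoxy-4-(methoxymethoxy)phenyl]-5,7-bis(methoxymethoxy)chroman-4-one
Product: 16 (2S)-6,8-diallyl-2-(3-allyl-4-hydroxy-5-methoxyphenyl)-5,7-dihydroxychroman-4-one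
Conditions: 3 M aq. HCl, MeOH, 50 °C
Reagents that add atoms: none
Why: Acid-catalysed transacetalisation removes the three MOM groups; terminal allyl groups are not protonated under these conditions and C2 is not epimerised, because there is no base to open the ring to the chalcone.

**Step 11**
Reactants: 16 (2S)-6,8-diallyl-2-(3-allyl-4-hydroxy-5-methoxyphenyl)-5,7-dihydroxychroman-4-one; 17 2-methyl-2-butene
Product: 18 (2S)-5,7-dihydroxy-2-[4-hydroxy-3-methoxy-5-(3-methylbut-2-en-1-yl)phenyl]-6,8-bis(3-methylbut-2-en-1-yl)chroman-4-one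
Conditions: Grubbs II (10 mol%, in portions), 1,4-benzoquinone (10 mol%), 17/CH2Cl2 3:1, 40 °C, sealed tube
Reagents that add atoms: 2-methyl-2-butene (17), CC=C(C)C
Why: Olefin cross-metathesis by the Chauvin cycle: each terminal ArCH2CH=CH2 enters a ruthenacyclobutane and the resulting carbene exchanges with 2-methyl-2-butene, so the terminal CH2 is replaced by C(CH3)2 and propene is released at each of the three sites. The closest known reaction is the cross-metathesis of o-allylphenols and other allylarenes with 2-methyl-2-butene to prenylarenes, which tolerates free phenols and aryl ketones. No ring is closed and no stereocentre is formed; C2 is remote from the reacting alkenes and cannot epimerise under these neutral conditions. The step needs complete exchange at all three sites without homodimerisation or allyl-to-propenyl migration. Using the alkene partner as co-solvent drives each site forward, the trisubstituted prenyl products are too hindered to re-enter the cycle, and benzoquinone intercepts ruthenium hydrides. The 6- and 8-allyl groups sit meta across C7 and the 5′-allyl on the other ring, so no ring-closing pathway gives an unstrained ring.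

**Compound list**
1 | 2,4,6-trihydroxyacetophenone | CC(=O)c1c(O)cc(O)cc1O | starting material
2 | allyl bromide | C=CCBr | starting material
3 | 1-[2,4-bis(allyloxy)-6-hydroxyphenyl]ethanone | CC(=O)c1c(O)cc(OCC=C)cc1OCC=C | intermediate
4 | 1-(3,5-diallyl-2,4,6-trihydroxyphenyl)ethanone | CC(=O)c1c(O)c(CC=C)c(O)c(CC=C)c1O | intermediate
5 | 1-[3,5-diallyl-2-hydroxy-4,6-bis(methoxymethoxy)phenyl]ethanone | CC(=O)c1c(O)c(CC=C)c(OCOC)c(CC=C)c1OCOC | intermediate
6 | (E)-1-[3,5-diallyl-2-hydroxy-4,6-bis(methoxymethoxy)phenyl]-3-(dimethylamino)prop-2-en-1-one | CN(C)/C=C/C(=O)c1c(O)c(CC=C)c(OCOC)c(CC=C)c1OCOC | intermediate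
7 | 6,8-diallyl-5,7-bis(methoxymethoxy)-4H-chromen-4-one | O=c1ccoc2c(CC=C)c(OCOC)c(CC=C)c(OCOC)c12 | intermediate
8 | 4-bromo-2-methoxyphenol | COc1cc(Br)ccc1O | starting material
9 | 1-(allyloxy)-4-bromo-2-methoxybenzene | COc1cc(Br)ccc1OCC=C | intermediate
10 | 2-allyl-4-bromo-6-methoxyphenol | COc1cc(Br)cc(CC=C)c1O | intermediate
11 | 1-allyl-5-bromo-3-methoxy-2-(methoxymethoxy)benzene | COc1cc(Br)cc(CC=C)c1OCOC | intermediate
12 | [3-allyl-5-methoxy-4-(methoxymethoxy)phenyl]lithium | [Li]c1cc(CC=C)c(OCOC)c(OC)c1 | intermediate
13 | lithium [3-allyl-5-methoxy-4-(methoxymethoxy)phenyl]triisopropoxyborate | [Li+].CC(C)O[B-](OC(C)C)(OC(C)C)c1cc(CC=C)c(OCOC)c(OC)c1 | intermediate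
14 | [3-allyl-5-methoxy-4-(methoxymethoxy)phenyl]boronic acid | COc1cc(B(O)O)cc(CC=C)c1OCOC | intermediate
15 | (2S)-6,8-diallyl-2-[3-allyl-5-methoxy-4-(methoxymethoxy)phenyl]-5,7-bis(methoxymethoxy)chroman-4-one | COc1cc([C@@H]2CC(=O)c3c(OCOC)c(CC=C)c(OCOC)c(CC=C)c3O2)cc(CC=C)c1OCOC | intermediate
16 | (2S)-6,8-diallyl-2-(3-allyl-4-hydroxy-5-methoxyphenyl)-5,7-dihydroxychroman-4-one | COc1cc([C@@H]2CC(=O)c3c(O)c(CC=C)c(O)c(CC=C)c3O2)cc(CC=C)c1O | intermediate
17 | 2-methyl-2-butene | CC=C(C)C | starting material
18 | (2S)-5,7-dihydroxy-2-[4-hydroxy-3-methoxy-5-(3-methylbut-2-en-1-yl)phenyl]-6,8-bis(3-methylbut-2-en-1-yl)chroman-4-one (CNP0235424.1) | COc1cc([C@@H]2CC(=O)c3c(O)c(CC=C(C)C)c(O)c(CC=C(C)C)c3O2)cc(CC=C(C)C)c1O | target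

**Step count**
Total: 11 steps. Longest linear sequence: 7 steps (1 → 3 → 4 → 5 → 7 → 15 → 16 → 18; the B-ring branch 8 → 14 is 4 steps and joins at step 9).

**Steps most likely to fail**

Step 9. Carbometalation of the electron-rich 5,7-dialkoxychromone may be slow, so that protodeboronation of the electron-rich boronic acid outruns it. Hydroxide may also open the product to the chalcone and erode the configuration at C2. The fallback sets out from 11 and 5 and comes back at 15. Bromide 11 is lithiated as in step 8 and the aryllithium 12 is quenched with DMF to give 3-allyl-5-methoxy-4-(methoxymethoxy)benzaldehyde F1. Claisen–Schmidt condensation of F1 with acetophenone 5 (KOH, EtOH, rt) should give (E)-1-[3,5-diallyl-2-hydroxy-4,6-bis(methoxymethoxy)phenyl]-3-[3-allyl-5-methoxy-4-(methoxymethoxy)phenyl]prop-2-en-1-one F2. NaOAc in refluxing EtOH should close it by oxa-Michael addition to racemic 6,8-diallyl-2-[3-allyl-5-methoxy-4-(methoxymethoxy)phenyl]-5,7-bis(methoxymethoxy)chroman-4-one F3. Kinetic resolution by Ru–TsDPEN transfer hydrogenation (HCO2H/Et3N), using the catalyst antipode that reduces the (2R)-ketone faster, should leave the (2S)-ketone 15. The (2R)-ketone is converted into (2R,4R)-6,8-diallyl-2-[3-allyl-5-methoxy-4-(methoxymethoxy)phenyl]-5,7-bis(methoxymethoxy)chroman-4-ol F4, which is removed by chromatography; the allyl groups are not reduced.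

Step 11. Exchange may stop at one or two of the three sites, ruthenium hydrides may move the allyl double bonds into conjugation, or the free polyphenol may deactivate the catalyst. The fallback sets out from 15 and comes back at 18. The cross-metathesis with 17 (Grubbs II, 17/CH2Cl2, 40 °C) is run on the fully masked flavanone to give (2S)-2-[3-methoxy-4-(methoxymethoxy)-5-(3-methylbut-2-en-1-yl)phenyl]-5,7-bis(methoxymethoxy)-6,8-bis(3-methylbut-2-en-1-yl)chroman-4-one F5. The MOM groups are then removed with catalytic HCl in MeOH at rt, the reaction being stopped as soon as F5 is consumed so that the prenyl groups do not cyclise onto the phenols, which should give 18.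

Step 4. The peri MOM ether may be lost during the acid-assisted ring closure, or closure may stay incomplete under acid mild enough to spare it. The fallback sets out from 5 and comes back at 7. The enaminone 6 is made as before and cyclised with conc. HCl in MeOH at reflux, accepting loss of both MOM groups, to give 6,8-diallyl-5,7-dihydroxy-4H-chromen-4-one F6. Both phenols, including the chelated 5-OH, are then re-protected with NaH and MOMCl in DMF (0 °C to rt) to give 7.

**Further compounds**
F1 | step 9 | 3-allyl-5-methoxy-4-(methoxymethoxy)benzaldehyde | COc1cc(C=O)cc(CC=C)c1OCOC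
F2 | step 9 | (E)-1-[3,5-diallyl-2-hydroxy-4,6-bis(methoxymethoxy)phenyl]-3-[3-allyl-5-methoxy-4-(methoxymethoxy)phenyl]prop-2-en-1-one | COc1cc(/C=C/C(=O)c2c(O)c(CC=C)c(OCOC)c(CC=C)c2OCOC)cc(CC=C)c1OCOC
F3 | step 9 | racemic 6,8-diallyl-2-[3-allyl-5-methoxy-4-(methoxymethoxy)phenyl]-5,7-bis(methoxymethoxy)chroman-4-one | COc1cc(C2CC(=O)c3c(OCOC)c(CC=C)c(OCOC)c(CC=C)c3O2)cc(CC=C)c1OCOC
F4 | step 9 | (2R,4R)-6,8-diallyl-2-[3-allyl-5-methoxy-4-(methoxymethoxy)phenyl]-5,7-bis(methoxymethoxy)chroman-4-ol | COc1cc([C@H]2C[C@@H](O)c3c(OCOC)c(CC=C)c(OCOC)c(CC=C)c3O2)cc(CC=C)c1OCOC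
F5 | step 11 | (2S)-2-[3-methoxy-4-(methoxymethoxy)-5-(3-methylbut-2-en-1-yl)phenyl]-5,7-bis(methoxymethoxy)-6,8-bis(3-methylbut-2-en-1-yl)chroman-4-one | COc1cc([C@@H]2CC(=O)c3c(OCOC)c(CC=C(C)C)c(OCOC)c(CC=C(C)C)c3O2)cc(CC=C(C)C)c1OCOC
F6 | step 4 | 6,8-diallyl-5,7-dihydroxy-4H-chromen-4-one | O=c1ccoc2c(CC=C)c(O)c(CC=C)c(O)c12
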